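**Plan**
- Retrosynthesis: the two bonds that tie the resorcinol ring into the seven-membered ring (resorcinol C to benzofuran C3, and the adjacent resorcinol C to the ketone α-carbon) are cut together. This gives 3,5-bis(benzyloxy)benzyne and a 3-iodo-2-arylbenzofuran with an ArCH2C(=O) group at C4. The ketone is then cut at C(=O)–CH2 (nitrile plus benzyl Grignard) and the furan ring at O1–C2 and C3–I (alkyne iodocyclization).
- Enabling feature: C3 and the ketone α-carbon sit on the peri positions C3/C4 of the benzofuran, five atoms apart. Direct C3–Cα closure would give a strained peri-fused five-membered ring, so an arylpalladium at C3 must wait for a two-carbon unit. Insertion of the aryne turns this 1,5-pair into the seven-membered ring, and the 3-benzyloxy group of the aryne steers C3 to the remote aryne carbon.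
- Forward order: benzonitrile ring, then furan ring with the C3–I handle built in, then ketone side chain, then [5+2] aryne annulation (seven-membered ring and resorcinol ring in one step), then stereocenter, then debenzylation.
- Stereochemistry: the single stereocenter is formed racemic in the basic annulation. It is then set by asymmetric transfer hydrogenation with dynamic kinetic resolution (cis-(S,S) alcohol) and reoxidation; the final hydrogenolysis is neutral.

Key step: step 9

Assumption: the (S) methine α to the ketone is treated as labile to base, so after it is set only neutral or weakly acidic, non-enolizing conditions are used; the benzyl-protected building blocks 4, 7 and 11 are taken as commercially available.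

**Route**

Step 1
Reactants: 1 3,5-dihydroxybenzonitrile
Product: 2 3,5-bis(benzyloxy)benzonitrile
Conditions: BnBr, K2CO3, DMF, 60 °C
Reagents that add atoms: benzyl bromide, BrCc1ccccc1
Why: Williamson etherification of both phenoxides with a reactive benzylic bromide should proceed cleanly, the nitrile being inert.

Step 2
Reactants: 2 3,5-bis(benzyloxy)benzonitrile
Product: 3 2-bromo-3,5-bis(benzyloxy)benzonitrile
Conditions: NBS (1.0 equiv), MeCN, rt, dark
Reagents that add atoms: N-bromosuccinimide, O=C1CCC(=O)N1Br
Why: Electrophilic aromatic bromination should occur at C2 (ortho to one ether, para to the other), as with other 3,5-dialkoxybenzoyl compounds, because C4 between the two benzyloxy groups is more hindered.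

Step 3
Reactants: 3 2-bromo-3,5-bis(benzyloxy)benzonitrile; 4 1-(benzyloxy)-4-ethynylbenzene
Product: 5 3,5-bis(benzyloxy)-2-{[4-(benzyloxy)phenyl]ethynyl}benzonitrile
Conditions: PdCl2(PPh3)2 (5 mol %), CuI (5 mol %), Et3N, DMF, 80 °C
Reagents that add atoms: none
Why: Sonogashira coupling, in which the ortho nitrile activates the otherwise electron-rich aryl bromide toward oxidative addition.

Step 4
Reactants: 5 3,5-bis(benzyloxy)-2-{[4-(benzyloxy)phenyl]ethynyl}benzonitrile
Product: 6 6-(benzyloxy)-2-[4-(benzyloxy)phenyl]-3-iodo-1-benzofuran-4-carbonitrile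
Conditions: I2 (2 equiv), CH2Cl2, rt; aq. Na2S2O3 work-up
Reagents that add atoms: iodine, II
Why: Larock iodocyclization, in which the iodonium-activated alkyne is attacked 5-endo-dig by the ortho ether oxygen at the carbon bearing the electron-rich aryl group and the oxonium ion is debenzylated by iodide; the linear nitrile cannot take part, and the C3–I bond is placed unambiguously.

Step 5
Reactants: 6 6-(benzyloxy)-2-[4-(benzyloxy)phenyl]-3-iodo-1-benzofuran-4-carbonitrile; 7 4-(benzyloxy)benzyl chloride
Product: 10 1-{6-(benzyloxy)-2-[4-(benzyloxy)phenyl]-3-iodo-1-benzofuran-4-yl}-2-[4-(benzyloxy)phenyl]ethan-1-one, via benzylic Grignard reagent 8 (not isolated), via magnesium ketimine 9 (not isolated)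
Conditions: 7, Mg, THF, 0 °C; then 6, THF/PhMe, 0 °C to rt; then 1 M HCl, rt
Reagents that add atoms: water, O
Why: Grignard addition to a nitrile stops at the ketimine salt and gives the ketone on acidic hydrolysis, and a resonance-stabilized benzylic Grignard reagent is a poor partner for iodine–magnesium exchange, so the aryl iodide should survive.

Step 6
Reactants: 11 3,5-bis(benzyloxy)phenol
Product: 12 3,5-bis(benzyloxy)phenyl N-isopropylcarbamate
Conditions: i-PrNCO, Et3N (cat.), CH2Cl2, rt
Reagents that add atoms: isopropyl isocyanate, CC(C)N=C=O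
Why: Base-catalyzed addition of the phenol to the isocyanate installs a directing group that is cleaved under mild conditions later.

Step 7
Reactants: 12 3,5-bis(benzyloxy)phenyl N-isopropylcarbamate
Product: 15 3,5-bis(benzyloxy)-2-(trimethylsilyl)phenyl N-isopropylcarbamate, via N-silyl carbamate 13 (not isolated), via N,C-disilyl carbamate 14 (not isolated)
Conditions: TBSOTf, TMEDA, Et2O, 0 °C to rt; then n-BuLi, TMEDA, −78 °C; then TMSCl, −78 °C to rt; aq. NaHSO4 work-up
Reagents that add atoms: chlorotrimethylsilane, C[Si](C)(C)Cl
Why: Snieckus–Hoppe directed ortho metalation of the N-silylated carbamate occurs at the position flanked by the carbamate and a benzyloxy group (both such positions are equivalent by symmetry), the aryllithium is silylated, and the N–Si bond is hydrolyzed on work-up.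

Step 8
Reactants: 15 3,5-bis(benzyloxy)-2-(trimethylsilyl)phenyl N-isopropylcarbamate
Product: 17 3,5-bis(benzyloxy)-2-(trimethylsilyl)phenyl trifluoromethanesulfonate, via silylphenol 16 (not isolated)
Conditions: DBU, Et2NH, MeCN, 40 °C; then PhNTf2, rt
Reagents that add atoms: N-phenylbis(trifluoromethanesulfonimide), O=S(=O)(N(c1ccccc1)S(=O)(=O)C(F)(F)F)C(F)(F)F
Why: E1cB cleavage of the N-monosubstituted carbamate gives the phenoxide (the isocyanate is trapped by Et2NH as a urea), which is triflated in the same flask to the Kobayashi-type aryne precursor.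

Step 9
Reactants: 10 1-{6-(benzyloxy)-2-[4-(benzyloxy)phenyl]-3-iodo-1-benzofuran-4-yl}-2-[4-(benzyloxy)phenyl]ethan-1-one; 17 3,5-bis(benzyloxy)-2-(trimethylsilyl)phenyl trifluoromethanesulfonate
Product: 19 rac-penta-O-benzylhopeafuran, via aryne 18 (not isolated)
Conditions: Pd(dba)2 (10 mol %), P(o-tol)3 (20 mol %), CsF, Cs2CO3, PhMe/MeCN (4:1), 90 °C, slow addition of 17 (1.5 equiv)
Reagents that add atoms: none
Why: Proposed new method: zerovalent palladium inserts into the C3–I bond of 10, the ketone is enolized by Cs2CO3 and binds the arylpalladium as a six-membered O-bound enolate chelate that cannot reductively eliminate (C3–Cα or C3–O closure would give a peri-fused five-membered ring across C3/C4 of the benzofuran), aryne 18 released slowly from 17 by CsF then inserts into the Pd–C3 bond, and C–C reductive elimination from the resulting aryl(enolate)palladium forms the aryl–Cα bond. The closest known reaction types are the palladium-catalyzed annulation of arynes by aryl halides that carry a pendant nucleophile or C–H bond (carbopalladation of the aryne, then ring closure) and the palladium-catalyzed intramolecular α-arylation of ketones, which have not been merged to close a seven-membered ring on a peri-acyl heteroaryl halide. The seven-membered ring is closed as a formal [5+2] annulation (C3–C3a–C4–C(=O)–Cα plus the two aryne carbons) by reductive elimination from an eight-membered palladacycle, and the resorcinol ring arrives intact. The new stereocenter at Cα is not controlled here, because this doubly benzylic α-keto methine equilibrates under the basic conditions; 19 is expected racemic and step 10 sets the configuration. Regiochemistry requires C3 to bond to the aryne carbon remote from the 3-benzyloxy group and palladium to end on the carbon next to it, which is the usual outcome for 3-alkoxybenzynes (attack at the more distorted, less hindered carbon; palladium beside the inductively stabilizing ether). Chemoselectivity over C–H palladation of the C2 aryl ring and over uncatalyzed enolate addition to the aryne should come from the chelating enolate, the carbonate base (no carboxylate, no strong base) and the low stationary concentration of aryne.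

Step 10
Reactants: 19 rac-penta-O-benzylhopeafuran
Product: 20 cis-(S,S)-penta-O-benzyl hopeafuran alcohol
Conditions: RuCl[(S,S)-TsDPEN](p-cymene) (5 mol %), HCO2H/Et3N (5:2), DMF, 40 °C
Reagents that add atoms: none
Why: Noyori–Ikariya asymmetric transfer hydrogenation with dynamic kinetic resolution, in which Et3N racemizes the acidic α-methine and the (S,S) catalyst (conjugated benzofuran ring in the CH/π site, the same sense as acetophenone and 1-tetralone) should give the (S)-carbinol by hydride delivery anti to the α-aryl group, so that the cis alcohol with the (S)-methine accumulates.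

Step 11
Reactants: 20 cis-(S,S)-penta-O-benzyl hopeafuran alcohol
Product: 21 (S)-penta-O-benzylhopeafuran
Conditions: Dess–Martin periodinane, CH2Cl2, 0 °C to rt
Reagents that add atoms: none
Why: Dess–Martin oxidation returns the ketone under non-basic, non-enolizing conditions, so the methine configuration set in step 10 should be kept.

Step 12
Reactants: 21 (S)-penta-O-benzylhopeafuran
Product: 22 hopeafuran
Conditions: H2 (1 atm), Pd/C (10 %), THF/MeOH, rt
Reagents that add atoms: none
Why: Neutral hydrogenolysis of the five benzyl ethers should be faster than reduction of the hindered diaryl-flanked ketone and offers no base or strong acid to enolize the stereocenter.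

**Compound list**

1 | 3,5-dihydroxybenzonitrile | N#Cc1cc(O)cc(O)c1 | starting material
2 | 3,5-bis(benzyloxy)benzonitrile | N#Cc1cc(OCc2ccccc2)cc(OCc2ccccc2)c1 | intermediate
3 | 2-bromo-3,5-bis(benzyloxy)benzonitrile | N#Cc1cc(OCc2ccccc2)cc(OCc2ccccc2)c1Br | intermediate
4 | 1-(benzyloxy)-4-ethynylbenzene | C#Cc1ccc(OCc2ccccc2)cc1 | starting material
5 | 3,5-bis(benzyloxy)-2-{[4-(benzyloxy)phenyl]ethynyl}benzonitrile | N#Cc1cc(OCc2ccccc2)cc(OCc2ccccc2)c1C#Cc1ccc(OCc2ccccc2)cc1 | intermediate
6 | 6-(benzyloxy)-2-[4-(benzyloxy)phenyl]-3-iodo-1-benzofuran-4-carbonitrile | N#Cc1cc(OCc2ccccc2)cc2oc(-c3ccc(OCc4ccccc4)cc3)c(I)c12 | intermediate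
7 | 4-(benzyloxy)benzyl chloride | ClCc1ccc(OCc2ccccc2)cc1 | starting material
8 | [4-(benzyloxy)benzyl]magnesium chloride (not isolated) | Cl[Mg]Cc1ccc(OCc2ccccc2)cc1 | intermediate
9 | N-chloromagnesio ketimine from 6 and 8 (not isolated) | Cl[Mg]N=C(Cc1ccc(OCc2ccccc2)cc1)c1cc(OCc2ccccc2)cc2oc(-c3ccc(OCc4ccccc4)cc3)c(I)c12 | intermediate
10 | 1-{6-(benzyloxy)-2-[4-(benzyloxy)phenyl]-3-iodo-1-benzofuran-4-yl}-2-[4-(benzyloxy)phenyl]ethan-1-one | O=C(Cc1ccc(OCc2ccccc2)cc1)c1cc(OCc2ccccc2)cc2oc(-c3ccc(OCc4ccccc4)cc3)c(I)c12 | intermediate
11 | 3,5-bis(benzyloxy)phenol | Oc1cc(OCc2ccccc2)cc(OCc2ccccc2)c1 | starting material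
12 | 3,5-bis(benzyloxy)phenyl N-isopropylcarbamate | CC(C)NC(=O)Oc1cc(OCc2ccccc2)cc(OCc2ccccc2)c1 | intermediate
13 | 3,5-bis(benzyloxy)phenyl N-(tert-butyldimethylsilyl)-N-isopropylcarbamate (not isolated) | CC(C)N(C(=O)Oc1cc(OCc2ccccc2)cc(OCc2ccccc2)c1)[Si](C)(C)C(C)(C)C | intermediate
14 | 3,5-bis(benzyloxy)-2-(trimethylsilyl)phenyl N-(tert-butyldimethylsilyl)-N-isopropylcarbamate (not isolated) | CC(C)N(C(=O)Oc1cc(OCc2ccccc2)cc(OCc2ccccc2)c1[Si](C)(C)C)[Si](C)(C)C(C)(C)C | intermediate
15 | 3,5-bis(benzyloxy)-2-(trimethylsilyl)phenyl N-isopropylcarbamate | CC(C)NC(=O)Oc1cc(OCc2ccccc2)cc(OCc2ccccc2)c1[Si](C)(C)C | intermediate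
16 | 3,5-bis(benzyloxy)-2-(trimethylsilyl)phenol (not isolated) | Oc1cc(OCc2ccccc2)cc(OCc2ccccc2)c1[Si](C)(C)C | intermediate
17 | 3,5-bis(benzyloxy)-2-(trimethylsilyl)phenyl trifluoromethanesulfonate | FC(F)(F)S(=O)(=O)Oc1cc(OCc2ccccc2)cc(OCc2ccccc2)c1[Si](C)(C)C | intermediate
18 | 3,5-bis(benzyloxy)benzyne (not isolated) | C1#CC(OCc2ccccc2)=CC(OCc2ccccc2)=C1 | intermediate
19 | rac-penta-O-benzylhopeafuran (racemic at the methine α to the ketone) | O=C1c2cc(OCc5ccccc5)cc3oc(-c4ccc(OCc5ccccc5)cc4)c(c23)-c2cc(OCc5ccccc5)cc(OCc5ccccc5)c2C1c1ccc(OCc5ccccc5)cc1 | intermediate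
20 | cis-(S,S)-penta-O-benzyl hopeafuran alcohol (secondary alcohol in place of the ketone; carbinol carbon S, adjacent diarylmethine carbon S, OH and 4-benzyloxyphenyl cis on the seven-membered ring) | O[C@@H]1c2cc(OCc5ccccc5)cc3oc(-c4ccc(OCc5ccccc5)cc4)c(c23)-c2cc(OCc5ccccc5)cc(OCc5ccccc5)c2[C@@H]1c1ccc(OCc5ccccc5)cc1 | intermediate
21 | (S)-penta-O-benzylhopeafuran | O=C1c2cc(OCc5ccccc5)cc3oc(-c4ccc(OCc5ccccc5)cc4)c(c23)-c2cc(OCc5ccccc5)cc(OCc5ccccc5)c2[C@@H]1c1ccc(OCc5ccccc5)cc1 | intermediate
22 | hopeafuran, (S) at the methine α to the ketone | O=C1c2cc(O)cc3oc(-c4ccc(O)cc4)c(c23)-c2cc(O)cc(O)c2[C@@H]1c1ccc(O)cc1 | target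

**Count and risks**

Total steps: 12. Longest linear sequence: 9 (steps 1 to 5 and 9 to 12); steps 6 to 8 are the side branch to the aryne precursor.

Steps most likely to fail:

1. Step 9 (bears the label). The arylpalladium may be diverted before or after aryne insertion: by C–H palladation of the C2 aryl ring or the α-aryl ring, by protodepalladation, by a second aryne insertion, or by insertion with reversed regiochemistry. Uncatalyzed addition of the free enolate to the aryne may also compete. The fallback forms the two bonds one after the other by known chemistry. It sets out from 10: Suzuki–Miyaura coupling with commercial 3,5-bis(benzyloxy)phenylboronic acid (Pd(PPh3)4, K2CO3, dioxane/H2O, 90 °C) should give the 3-aryl ketone F1. Regitz diazo transfer onto its activated benzylic methylene (p-ABSA, DBU, MeCN) should give the α-diazo ketone F2. Dirhodium tetraacetate, Rh2(OAc)4, in CH2Cl2 should then effect intramolecular carbenoid aromatic substitution at the ring carbon ortho to the biaryl bond (ortho and para to the two ethers; both such carbons are equivalent), closing the seven-membered ring and coming back to the route at 19.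

2. Step 10. Hydride transfer to the hindered, doubly aryl-flanked ketone may be slow, racemization of the methine may not keep pace with reduction, or hydride delivery syn to the α-aryl group (trans alcohol) would invert the sense at the methine. The fallback replaces reduction and reoxidation by enantioselective protonation. It sets out from 19: KHMDS, then TMSCl in THF at −78 °C should give the trimethylsilyl enol ether F3. Protonation of F3 with a chiral BINOL-derived N-triflyl thiophosphoramide catalyst and 2,4,6-trimethylphenol as the stoichiometric proton source (catalyst enantiomer chosen by trial) comes back to the route at 21, bypassing 20.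

3. Step 5. Iodine–magnesium exchange at C3 or Wurtz-type coupling may compete with slow addition to the peri-hindered nitrile. The fallback avoids a Grignard reagent in the presence of the aryl iodide. It sets out from 6: DIBAL-H in CH2Cl2 at −78 °C, then aqueous HCl, should give the aldehyde F4. Zinc-mediated Barbier benzylation with 7 (Zn, THF/aq. NH4Cl), which tolerates aryl iodides, should give the racemic secondary alcohol F5. Dess–Martin oxidation of F5 comes back to the route at 10.

Further compounds
F1 | step 9 | 1-{6-(benzyloxy)-2-[4-(benzyloxy)phenyl]-3-[3,5-bis(benzyloxy)phenyl]-1-benzofuran-4-yl}-2-[4-(benzyloxy)phenyl]ethan-1-one | O=C(Cc1ccc(OCc2ccccc2)cc1)c1cc(OCc2ccccc2)cc2oc(-c3ccc(OCc4ccccc4)cc3)c(-c3cc(OCc4ccccc4)cc(OCc4ccccc4)c3)c12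
F2 | step 9 | 1-{6-(benzyloxy)-2-[4-(benzyloxy)phenyl]-3-[3,5-bis(benzyloxy)phenyl]-1-benzofuran-4-yl}-2-[4-(benzyloxy)phenyl]-2-diazoethan-1-one | O=C(C(=[N+]=[N-])c1ccc(OCc2ccccc2)cc1)c1cc(OCc2ccccc2)cc2oc(-c3ccc(OCc4ccccc4)cc3)c(-c3cc(OCc4ccccc4)cc(OCc4ccccc4)c3)c12
F3 | step 10 | trimethylsilyl enol ether of 19 (C(OSiMe3)=C(aryl) double bond in the seven-membered ring) | C[Si](C)(C)OC1=C(c2ccc(OCc5ccccc5)cc2)c2c(OCc5ccccc5)cc(OCc5ccccc5)cc2-c2c(-c4ccc(OCc5ccccc5)cc4)oc3cc(OCc5ccccc5)cc1c23
F4 | step 5 | 6-(benzyloxy)-2-[4-(benzyloxy)phenyl]-3-iodo-1-benzofuran-4-carbaldehyde | O=Cc1cc(OCc2ccccc2)cc2oc(-c3ccc(OCc4ccccc4)cc3)c(I)c12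
F5 | step 5 | rac-1-{6-(benzyloxy)-2-[4-(benzyloxy)phenyl]-3-iodo-1-benzofuran-4-yl}-2-[4-(benzyloxy)phenyl]ethan-1-ol | OC(Cc1ccc(OCc2ccccc2)cc1)c1cc(OCc2ccccc2)cc2oc(-c3ccc(OCc4ccccc4)cc3)c(I)c12
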